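The closed, stirred vessel in front of you gets the last recipe below, and the earlier runs stand beside it.

| setting | blue | red | violet | flask |
|---|---|---|---|---|
| starting material | 6.7 mM | 15 mM | 10 mM | 10 mM |
| reagent | 6 mM | 6 mM | 3 mM | 6.00 mM |
| second substrate | 10 mM | 10 mM | 10 mM | 10.0 mM |
| remark | run made earlier | run made earlier | run made earlier |  |
| time |  |  |  | 10 min |

- blue (time / min: target / %): 0.833: 41.9; 2.50: 40.0; 5.00: 41.3; 8.00: 40.3; 10.0: 41.3
- red (time / min: target / %): 0.833: 26.9; 2.50: 27.8; 5.00: 27.9; 8.00: 26.1; 10.0: 27.1
- violet (time / min: target / %): 0.833: 19.7; 1.50: 18.4; 3.00: 17.7; 5.00: 18.4; 10.0: 16.8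

(each reading ± 1 percentage point)

- the reaction counts as stopped when no species that holds the starting material changes by six tenths of a point or more over the second half of the time

- the state of affairs at 10 min: stopped, and by what, or still going (the reagent has run out first / forward and back rates have come level / it is still moving / all of the starting material has reacted)
- target at 10 min, in percent of the starting material charged

The blue, red and violet runs show no trend beyond their scatter of 1 percentage point from the first reading at 0.833 min on, so expect your flask to have stopped well before 10 min. What stopped it is the open question, and I reckon it two ways.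

Way one takes a balance. From each run's mean reading, with starting material and reagent as charge minus target, form [target]/([starting material][reagent]):

blue: 2.74 mM target, ratio 0.213 mM⁻¹
red: 4.07 mM target, ratio 0.194 mM⁻¹
violet: 1.82 mM target, ratio 0.189 mM⁻¹

Their mean is the standing ratio, an apparent equilibrium constant, read as 0.198 mM⁻¹. For your flask:

x/((10 mM − x)(6.00 mM − x)) = 0.198 mM⁻¹, so x = 3.40 mM, or 34.0%

Way two spends the reagent wholly on the two substrates, with reagent as limiting reagent. The selectivity factor, ln(starting material left)/ln(second substrate left), reads 1.34, 1.48 and 1.60. The target of way one needs 1.38, inside that span. Both ways rest on the same readings, so this agreement checks nothing. Watch the reagent instead: way one leaves 2.60 mM of it, way two none.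

The forecast says forward and back rates have come level and 34%: “so I favour equilibrium, without certainty”.

The flask gives forward and back rates have come level and 34.4%, with 23% of the reagent standing beside 66% of the starting material at 10.0 min, and 1.18 mM of second product.

    starting material + reagent ⇌ target (K = 380 L mol⁻¹, k = 47.0 L mol⁻¹ s⁻¹)
    second substrate + reagent ⇌ second product (K = 97.0 L mol⁻¹, k = 62.0 L mol⁻¹ s⁻¹)

Now charge 24 mM of reagent, more than the 20.0 mM of both substrates together. Way two then ends with no starting material, while the standing ratio gives 7.64 mM of target, or 76.4%. That neighbour flask gives 80.5% of target, with 19.5% of the starting material still unbound.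

The data are calculated for an exercise, noise included.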